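The runs were computed from invented constants; the scatter is artificial.

The flask starts from equal amounts: 1.0 M of the left-handed substrate, as much of its mirror image, and 2.50 M of reagent, with a single-handed free catalyst.

- Saturday's: left-handed substrate 1 M; right-handed substrate 1 M; reagent 2.5 M; free catalyst 5 mM; precatalyst 110 mM; the very flask that is asked about, followed so far
- flask: left-handed substrate 1.0 M; reagent 2.50 M; free catalyst 5.0 mM; precatalyst 110 mM; right-handed substrate 1.0 M; time 10 h

Saturday's run (percent of the left-handed substrate and right-handed substrate together charged)

| time / min | left-handed product / % | right-handed product / % |
|---|---|---|
| 8.00 | 12 | 6 |
| 20.0 | 20 | 9 |
| 50.0 | 31 | 9 |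
| 120 | 43 | 13 |

(standard deviation of a reading: 1.5 percentage points)

- free catalyst is single-handed; left-handed substrate and right-handed substrate are mirror images of each other, charged as a racemate, each of them at the stated concentration
- the analysis behind the earlier runs scatters by 1.5 percentage points, standard deviation
- steps thought possible: 2 reagent -> self-condensation product; left-handed substrate + racemization catalyst <-> right-handed substrate + racemization catalyst; reagent + free catalyst + right-handed substrate -> free catalyst + right-handed product; 2 free catalyst <-> resting dimer; precatalyst -> racemization catalyst; reagent + free catalyst + left-handed substrate -> free catalyst + left-handed product
- an excess is below zero if the other one leads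

1. left-handed product and right-handed product together, in percent of the left-handed substrate and right-handed substrate charged together, at 10 h
2. excess of left-handed product over right-handed product in the product at 10 h
3. whether the exchange between left-handed substrate and right-handed substrate keeps pace with the reaction: how far the product's excess at 10 h gets from its value without exchange to its value with instant exchange (above 80 % keeps pace, below 20 % hardly takes part, else lags behind)

Equal amounts give me the zero of my scale: mirror images differ in nothing but handedness, so any excess in the product is the catalyst's preference. I therefore want the level excess, the excess of left-handed product over right-handed product while the two substrates stand level; it comes from the ratio of the two rates at equal concentrations, the selectivity factor, and it is the value with instant exchange.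

I read it from Saturday's run in two ways. The last reading alone gives 53.6 %, while the three earlier readings summed give 44.8 %. A preference left unaided drains the left-handed substrate, so the excess should sink along the run; here the later figure is higher than the earlier one, and I take the substrates to be held level by exchange.

The two still part, and the single reading is the one that cheats. Right-handed product reads 9 % at 20.0 min and 9 % at 50.0 min while left-handed product climbs from 20 % to 31 %, so the step between those two right-handed figures is hidden by the scatter of 1.5 percentage points, and a ratio taken from one reading carries that scatter. I therefore sum all the readings: 106 % left-handed against 37.0 % right-handed, a ratio of 2.86, and so a level excess of 48.3 %. That is my figure for the excess at 10 h, with exchange keeping pace.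

The forecast gives a yield of 85 % (72 % to 93 %), an excess of 52 % (42 % to 60 %), and says the exchange keeps pace: “So exchange has switched on, presumably as the precatalyst activates”. Its excess is higher than mine.

At 10 h the flask gives a yield of 81.9 % and an excess of 45.9 %; the exchange keeps pace, getting 96 % of the way.

    2 reagent → self-condensation product (k = 8.50 × 10⁻⁴ M⁻¹ min⁻¹)
    left-handed substrate + racemization catalyst ⇌ right-handed substrate + racemization catalyst, rate k2*[racemization catalyst]*[left-handed substrate] forward; the back reaction follows from the equilibrium constant (k = 14.0 M⁻¹ min⁻¹)
    reagent + free catalyst + right-handed substrate → free catalyst + right-handed product (k = 1.30 M⁻² min⁻¹)
    2 free catalyst ⇌ resting dimer (K = 630 M⁻¹, k = 8.90 M⁻¹ min⁻¹)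
    precatalyst → racemization catalyst (k = 0.00650 min⁻¹)
    reagent + free catalyst + left-handed substrate → free catalyst + left-handed product (k = 3.60 M⁻² min⁻¹)

The level excess splits this flask's yield into 60.7 % left-handed product, and the flask holds 59.7 %. A neighbour flask charged with 0.62 M of reagent, everything else held, reaches a yield of 28.8 %, with 1.90 % of its reagent left. The same split gives 21.4 % left-handed product there. That neighbour holds 21.1 % of it, at an excess of 46.7 %, with 35.6 % still standing as right-handed substrate.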